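The substrate has more than one way to go, and the question is how the four flasks divide it.

| flask | substrate | coupling partner | temperature | remark | time |
|---|---|---|---|---|---|
| east | 13 mM | 26 mM | 55 °C | run made earlier |  |
| west | 13 mM | 13 mM | 70 °C | run made earlier |  |
| south | 13 mM | 20 mM | 55 °C | run made earlier |  |
| oak | 13 mM | 26.0 mM |  | everything together at the start at 50 °C, warmed to 70 °C at 50 s | 2.0 min |
| elm | 13 mM | 26.0 mM (fed, over 50 s) | 70 °C | all else is in the flask from the start; the feed brings no volume worth counting | 2.0 min |
| alder | 13 mM (fed, over 50 s) | 26.0 mM |  | the addition at 50 °C, then warmed to 70 °C; the feed brings no volume worth counting | 2.0 min |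
| birch | 13 mM | 26.0 mM | 70 °C | everything together at the start | 2.0 min |

east run (percent of the substrate charged)

| time / min | target / % | side product A / % | substrate / % |
|---|---|---|---|
| 0.333 | 5.8 | 1.6 | 67.8 |
| 0.417 | 6.7 | 1.9 | 63.1 |
| 0.667 | 9.9 | 1.5 | 51.4 |
| 1.00 | 10.8 | 2.6 | 39.4 |
| 2.00 | 16.9 | 4.2 | 23.5 |
| 3.00 | 20.1 | 5.4 | 14.7 |

west run (percent of the substrate charged)

| time / s | target / % | side product A / % | substrate / % |
|---|---|---|---|
| 10.0 | 3.1 | 2.7 | 65.3 |
| 15.0 | 3.2 | 3.5 | 55.2 |
| 25.0 | 5.3 | 4.8 | 42.0 |
| 40.0 | 7.3 | 6.2 | 29.7 |
| 60.0 | 9.6 | 8.2 | 22.2 |
| 80.0 | 9.8 | 9.4 | 16.0 |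
| 90.0 | 9.9 | 9.8 | 15.3 |

south run (percent of the substrate charged)

| time / min | target / % | side product A / % | substrate / % |
|---|---|---|---|
| 0.333 | 4.9 | 0.9 | 68.3 |
| 0.500 | 5.9 | 1.3 | 58.8 |
| 0.833 | 8.3 | 3.2 | 45.7 |
| 1.33 | 11.1 | 3.5 | 32.5 |
| 2.00 | 13.2 | 4.0 | 25.1 |
| 3.00 | 16.0 | 5.6 | 16.3 |

(readings scatter by 0.5 percentage points)

- the numbers in the tables scatter by 0.5 percentage points (one standard deviation)
- a reading or a percentage of target counts all its forms, free or not

1. the best flask by share of target in target plus side product A; "all alike" if 1.5 percentage points covers them all (oak / elm / alder / birch / all alike)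
2. share of target in target plus side product A at the end, oak
3. share of target in target plus side product A at the end, elm
4. share of target in target plus side product A at the end, alder
5. share of target in target plus side product A at the end, birch

Tom and Vera disagree. Tom looks at the balance. In east at the last reading, 59.8 % of the substrate charged is in no measured species. He reads this as a hidden loss that grows with c(substrate). A slow substrate feed keeps c(substrate) low, so he backs alder.

Vera looks at the ratio of target to side product A. In east it goes from 3.62 to 3.72, while substrate falls from 67.8 % to 14.7 %. So c(substrate) drops out of the asked share, and the two paths act like two outlets of one tank.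

Multiply the charged c(coupling partner) by side product A over target, at the last reading. West gives 12.9 mM at 70 °C. This estimates the crossing concentration, the c(coupling partner) at which target and side product A form equally fast. It uses the charged value, but partner falls during west, so the estimate stands on the high side. It works like a filter's corner value: above it target leads, below it side product A leads. East gives 6.99 mM at 55 °C and south gives 7.00 mM, so the estimate is lower when cooler. The share, or selectivity, is c(coupling partner) over c(coupling partner) plus the crossing.

My reckoning follows Vera. Birch starts at 26.0 mM hot, which gives 66.8 % at the start. At 55 °C the same charge gives 78.8 %. Oak keeps its substrate cold for 50 s, while alder's has on average half of that time, so I put oak above alder and both above birch. Elm's feed delivers an average of 13.0 mM over its 50 s, counted before any loss of partner. That is about at my estimated crossing, which gives 50.2 %.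

The forecast is lower than my 55 °C figure for oak and higher than my figure for elm. It names oak, with oak 73.3 %, elm 56 %, alder 71.7 % and birch 69 %: “Elm is about 56, because partner is starved early”.

The flasks give oak 73.6 %, elm 54.4 %, alder 71.2 % and birch 67.1 %, so oak is best.

    substrate + coupling partner → target (k = 0.310 L mol⁻¹ s⁻¹, Ea = 54.0 kJ mol⁻¹)
    substrate → side product A (k = 0.00300 s⁻¹, Ea = 86.0 kJ mol⁻¹)
    2 substrate → side product B (k = 1.70 L mol⁻¹ s⁻¹, Ea = 54.0 kJ mol⁻¹)
    coupling partner → decomposed reagent (k = 0.00630 s⁻¹, Ea = 106 kJ mol⁻¹)
    crystals ⇌ target, rate k5*(cs5 - [target]) while solid is left; crystals form when [target] > cs5 (solubility = 1.40 mM, k = 2.10 s⁻¹)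
    (constants at 70 °C)

Tom's ground is side product B, where alder ends with 57.4 % of the substrate charged, less than oak's 60.3 %. The neighbour flask gets 6.5 mM of coupling partner by elm's feed. Its feed delivers an average of 3.25 mM, counted before any loss of partner, lower than the estimated crossing, so the share reckons to 20.1 %. The neighbour flask gives 23.5 %, with 11.2 % of side product A at the end.

Readings and results are simulated for an exercise; the scatter is artificial.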